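**Plan**

1. Retrosynthesis first removes the nine O-methyl groups, then cuts furan 2 (the dihydrofuran carrying 2,4- and 3,5-dihydroxyphenyl) at its ring A–CH and O–CH bonds, back to a ring A phenol and (E)-2,4,3',5'-tetramethoxystilbene.
2. Key cut: furan 1 (the dihydrofuran carrying 4-hydroxyphenyl) and the seven-membered ring share the bond from C-3 of furan 1 to ring A (the central benzene). Breaking this C–C bond and the O–C-2 bond of furan 1 turns the two sp3 carbons of furan 1 into the alkene carbons of a 4-methoxystilbene on ring B, tied to a symmetric 5-substituted resorcinol (ring A) by the CH(aryl)–CH2 bridge.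
3. The open precursor is cut at the stilbene C–C bond (Heck), the CH2–ring A bond (decarboxylative arylation) and the CH–aryl bond (conjugate arylation of a ring B cinnamate). A chalcone would give a three-carbon bridge, so the bridge is built from a cinnamate with loss of the carboxyl carbon.
4. Forward order: ring B cinnamate, diarylmethine, ring A, stilbene, seven-membered ring and furan 1 together, furan 2, free phenols.
5. Stereochemistry: the (R)-diarylmethine comes from rhodium/chiral diene catalysis and sets the alkene face in the key step. Both dihydrofurans close trans under thermodynamic control; the face of furan 2 relies on substrate control.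

Key step: step 8

Assumption: the (S,S) antipode of the diene ligand is taken to bind the enoate through its α-si face, as (S)-BINAP does; if the sense is the reverse, the (R,R) ligand is used and nothing else changes.

**Route**

Step 1
Reactants: 1 2-bromo-4,6-dimethoxybenzaldehyde; 2 triethyl phosphonoacetate
Product: 3 ethyl (E)-3-(2-bromo-4,6-dimethoxyphenyl)prop-2-enoate
Conditions: NaH, THF, 0 °C to rt
Reagents that add atoms: none
Why: Horner–Wadsworth–Emmons olefination of an aromatic aldehyde with a stabilised phosphonate gives the (E)-cinnamate, and the ortho bromide and methoxy groups are spectators.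

Step 2
Reactants: 3 ethyl (E)-3-(2-bromo-4,6-dimethoxyphenyl)prop-2-enoate; 4 (2,4-dimethoxyphenyl)boronic acid
Product: 6 (3R)-3-(2-bromo-4,6-dimethoxyphenyl)-3-(2,4-dimethoxyphenyl)propanoic acid, via ethyl ester 5 (not isolated)
Conditions: [RhCl(C2H4)2]2 (2.5 mol%), (S,S)-2,5-diphenylbicyclo[2.2.2]octa-2,5-diene (5.5 mol%), KOH (0.2 equiv), 4 (3 equiv), dioxane/H2O 10:1, 50 °C; then LiOH·H2O, MeOH/H2O, 50 °C; HCl work-up
Reagents that add atoms: lithium hydroxide, [Li+].[OH-]
Why: Hayashi–Miyaura rhodium-catalysed asymmetric 1,4-addition of an arylboronic acid to a cinnamate, in which the aryl–rhodium–diene complex inserts the enoate through its α-si face and so delivers the 2,4-dimethoxyphenyl group to the Si face of C-3 to set the (R)-diarylmethine, while monovalent rhodium leaves the aryl bromide alone and saponification in the same flask lets acid–base extraction remove excess boronic acid and 1,3-dimethoxybenzene.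

Step 3
Reactants: 6 (3R)-3-(2-bromo-4,6-dimethoxyphenyl)-3-(2,4-dimethoxyphenyl)propanoic acid
Product: 7 1,3-dioxoisoindolin-2-yl (3R)-3-(2-bromo-4,6-dimethoxyphenyl)-3-(2,4-dimethoxyphenyl)propanoate
Conditions: N-hydroxyphthalimide, N,N'-diisopropylcarbodiimide, DMAP (cat.), CH2Cl2, rt
Reagents that add atoms: N-hydroxyphthalimide, O=C1N(O)C(=O)c2ccccc12
Why: Steglich-type carbodiimide esterification gives the redox-active ester without touching the stereocentre β to the carbonyl.

Step 4
Reactants: 8 5-bromobenzene-1,3-diol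
Product: 9 1-bromo-3,5-bis(triisopropylsilyloxy)benzene
Conditions: TIPSCl, imidazole, DMF, rt
Reagents that add atoms: triisopropylsilyl chloride, CC(C)[Si](Cl)(C(C)C)C(C)C
Why: Standard silylation of phenols, chosen because the bulky silyl ethers survive Grignard formation and the Heck base and are later removed by fluoride without loss of any methyl ether.

Step 5
Reactants: 7 1,3-dioxoisoindolin-2-yl (3R)-3-(2-bromo-4,6-dimethoxyphenyl)-3-(2,4-dimethoxyphenyl)propanoate; 9 1-bromo-3,5-bis(triisopropylsilyloxy)benzene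
Product: 12 1-bromo-2-[(1R)-2-[3,5-bis(triisopropylsilyloxy)phenyl]-1-(2,4-dimethoxyphenyl)ethyl]-3,5-dimethoxybenzene, via arylmagnesium bromide 10 (not isolated), via diarylzinc 11 (not isolated)
Conditions: 9, Mg, LiCl, THF, rt; ZnCl2 (0.5 equiv per aryl); then 7, Fe(acac)3 (10 mol%), 1,2-bis(diphenylphosphino)benzene (12 mol%), THF/toluene, rt
Reagents that add atoms: none
Why: Iron-catalysed decarboxylative Negishi-type arylation of a redox-active ester, in which electron transfer releases CO2 and a primary radical that the aryl–iron species captures, the stereocentre β to the radical is kept, the iron–bisphosphine catalyst does not insert into the hindered aryl bromide, and fast capture is counted on to outrun a 1,2-aryl shift of the 2,2-diarylethyl radical.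

Step 6
Reactants: 12 1-bromo-2-[(1R)-2-[3,5-bis(triisopropylsilyloxy)phenyl]-1-(2,4-dimethoxyphenyl)ethyl]-3,5-dimethoxybenzene; 13 4-methoxystyrene
Product: 14 2-[(1R)-2-[3,5-bis(triisopropylsilyloxy)phenyl]-1-(2,4-dimethoxyphenyl)ethyl]-3,5-dimethoxy-1-[(E)-2-(4-methoxyphenyl)ethenyl]benzene
Conditions: Pd2(dba)3 (2.5 mol%), [HP(t-Bu)3]BF4 (10 mol%), Cy2NMe, 1,4-dioxane, 100 °C
Reagents that add atoms: none
Why: Mizoroki–Heck reaction of a hindered electron-rich aryl bromide with a bulky trialkylphosphine, where syn insertion at the terminal styrene carbon and syn β-hydride elimination give the (E)-stilbene and the amine base does not epimerise the diarylmethine.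

Step 7
Reactants: 14 2-[(1R)-2-[3,5-bis(triisopropylsilyloxy)phenyl]-1-(2,4-dimethoxyphenyl)ethyl]-3,5-dimethoxy-1-[(E)-2-(4-methoxyphenyl)ethenyl]benzene
Product: 15 5-[(2R)-2-(2,4-dimethoxyphenyl)-2-{2,4-dimethoxy-6-[(E)-2-(4-methoxyphenyl)ethenyl]phenyl}ethyl]benzene-1,3-diol
Conditions: TBAF, THF, 0 °C; NH4Cl work-up under argon
Reagents that add atoms: none
Why: Fluoride cleavage of aryl silyl ethers frees the resorcinol while methyl ethers, stilbene and stereocentre are inert.

Step 8
Reactants: 15 5-[(2R)-2-(2,4-dimethoxyphenyl)-2-{2,4-dimethoxy-6-[(E)-2-(4-methoxyphenyl)ethenyl]phenyl}ethyl]benzene-1,3-diol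
Product: 16 tetracyclic phenol: (2R,3R)-2-(4-methoxyphenyl)-2,3-dihydrobenzofuran-6-ol (furan 1 on ring A) whose C-3 and C-4 belong to a seven-membered ring completed by the dimethoxy ring B on C-3, the (R)-CH(2,4-dimethoxyphenyl) carbon on ring B and the CH2 on C-4
Conditions: FeCl3·6H2O (2.2 equiv), CH2Cl2/1,1,1,3,3,3-hexafluoropropan-2-ol 4:1, 0 °C, 2 mM, argon, slow addition of 15
Reagents that add atoms: none
Why: Proposed new method: FeCl3 oxidises the 4-methoxystilbene, the most electron-rich π-system of 15, to its radical cation, whose alkene carbon on ring B is attacked by a ring A carbon ortho to one hydroxyl and para to the other (7-exo-trig), and the resulting 4-methoxybenzyl radical is oxidised by a second equivalent of trivalent iron to the cation, which after rearomatisation is captured by the adjacent phenol oxygen (5-exo-trig onto the quinoid oxocarbenium form), so the seven-membered ring and furan 1 form in one operation. The closest known reactions are the oxidative [3+2] cycloaddition of phenols with electron-rich styrenes and the oxidative coupling of methoxystilbenes, neither of which has been used intramolecularly to close a seven-membered ring. C-3 of furan 1 (R) is set in the C–C bond formation by the resident (R)-diarylmethine: in the chair-like seven-membered transition state the 2,4-dimethoxyphenyl group should sit pseudo-equatorial, so that the arene adds to the alkene face that puts the new C–H anti to the C–H of that centre. C-2 of furan 1 (R) follows from C-3, because the oxygen closure is reversible in the acidic medium and should settle in the trans-2,3-disubstituted dihydrobenzofuran. The step needs oxidation of the stilbene before the resorcinol and the dimethoxyarenes, seven- rather than eight-membered closure, and no ambiguity on ring A; these are secured by the low oxidation potential of the stilbene, by the charge resting on the anisyl-bearing carbon, and by the symmetry of the 5-substituted resorcinol, whose two ortho carbons are equivalent and whose second hydroxyl is left for furan 2. High dilution is used to suppress intermolecular stilbene dimerisation.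

Step 9
Reactants: 17 diethyl (3,5-dimethoxybenzyl)phosphonate; 18 2,4-dimethoxybenzaldehyde
Product: 19 (E)-1-(2,4-dimethoxyphenyl)-2-(3,5-dimethoxyphenyl)ethene
Conditions: NaH, THF, 0 °C to rt
Reagents that add atoms: none
Why: Horner–Wadsworth–Emmons olefination of a benzylphosphonate with an aryl aldehyde gives the (E)-stilbene.

Step 10
Reactants: 16 tetracyclic phenol; 19 (E)-1-(2,4-dimethoxyphenyl)-2-(3,5-dimethoxyphenyl)ethene
Product: 20 nonamethyl ether of the target: 16 with a second trans-dihydrofuran (furan 2) fused to ring A through the former phenol oxygen (to C-2, S, bearing 2,4-dimethoxyphenyl) and the adjacent ring carbon next to the CH2 (to C-3, S, bearing 3,5-dimethoxyphenyl)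
Conditions: 19 (2 equiv, slow addition), FeCl3·6H2O (2.5 equiv), CH2Cl2/1,1,1,3,3,3-hexafluoropropan-2-ol 4:1, 0 °C
Reagents that add atoms: none
Why: Intermolecular oxidative [3+2] cycloaddition of a phenol with an electron-rich stilbene, in which the stilbene radical cation is attacked at its 3,5-dimethoxyphenyl-bearing carbon by the ring A carbon ortho to the free hydroxyl and para to the furan 1 oxygen, the 2,4-dimethoxybenzyl cation formed after a second oxidation is closed by the phenol oxygen to the trans-dihydrofuran, and the (S,S) sense depends on the folded seven-membered ring next to the reacting carbon shielding one face.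

Step 11
Reactants: 20 nonamethyl ether of the target
Product: 21 CNP0283541.1 (nonaphenol; furan 1 2R,3R; seven-membered ring CH(aryl) R; furan 2 2S,3S)
Conditions: BBr3 (excess), CH2Cl2, −78 °C to rt; MeOH, then H2O
Reagents that add atoms: none
Why: Lewis acid cleavage of the nine aryl methyl ethers, during which no stereocentre carries an acidic hydrogen and the trans-dihydrofurans, being the thermodynamic isomers, should re-close if a benzylic C–O bond ionises.

**Compound list**

1 | 2-bromo-4,6-dimethoxybenzaldehyde | COc1cc(OC)c(C=O)c(Br)c1 | starting material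
2 | triethyl phosphonoacetate | CCOC(=O)CP(=O)(OCC)OCC | starting material
3 | ethyl (E)-3-(2-bromo-4,6-dimethoxyphenyl)prop-2-enoate | CCOC(=O)/C=C/c1c(OC)cc(OC)cc1Br | intermediate
4 | (2,4-dimethoxyphenyl)boronic acid | COc1ccc(B(O)O)c(OC)c1 | starting material
5 | ethyl (3R)-3-(2-bromo-4,6-dimethoxyphenyl)-3-(2,4-dimethoxyphenyl)propanoate | CCOC(=O)C[C@H](c1ccc(OC)cc1OC)c1c(OC)cc(OC)cc1Br | intermediate
6 | (3R)-3-(2-bromo-4,6-dimethoxyphenyl)-3-(2,4-dimethoxyphenyl)propanoic acid | OC(=O)C[C@H](c1ccc(OC)cc1OC)c1c(OC)cc(OC)cc1Br | intermediate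
7 | 1,3-dioxoisoindolin-2-yl (3R)-3-(2-bromo-4,6-dimethoxyphenyl)-3-(2,4-dimethoxyphenyl)propanoate | O=C(C[C@H](c1ccc(OC)cc1OC)c1c(OC)cc(OC)cc1Br)ON1C(=O)c2ccccc2C1=O | intermediate
8 | 5-bromobenzene-1,3-diol | Oc1cc(O)cc(Br)c1 | starting material
9 | 1-bromo-3,5-bis(triisopropylsilyloxy)benzene | CC(C)[Si](Oc1cc(Br)cc(O[Si](C(C)C)(C(C)C)C(C)C)c1)(C(C)C)C(C)C | intermediate
10 | [3,5-bis(triisopropylsilyloxy)phenyl]magnesium bromide | Br[Mg]c1cc(O[Si](C(C)C)(C(C)C)C(C)C)cc(O[Si](C(C)C)(C(C)C)C(C)C)c1 | intermediate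
11 | bis[3,5-bis(triisopropylsilyloxy)phenyl]zinc | CC(C)[Si](Oc1cc([Zn]c2cc(O[Si](C(C)C)(C(C)C)C(C)C)cc(O[Si](C(C)C)(C(C)C)C(C)C)c2)cc(O[Si](C(C)C)(C(C)C)C(C)C)c1)(C(C)C)C(C)C | intermediate
12 | 1-bromo-2-[(1R)-2-[3,5-bis(triisopropylsilyloxy)phenyl]-1-(2,4-dimethoxyphenyl)ethyl]-3,5-dimethoxybenzene | CC(C)[Si](Oc1cc(C[C@H](c2ccc(OC)cc2OC)c2c(OC)cc(OC)cc2Br)cc(O[Si](C(C)C)(C(C)C)C(C)C)c1)(C(C)C)C(C)C | intermediate
13 | 4-methoxystyrene | C=Cc1ccc(OC)cc1 | starting material
14 | 2-[(1R)-2-[3,5-bis(triisopropylsilyloxy)phenyl]-1-(2,4-dimethoxyphenyl)ethyl]-3,5-dimethoxy-1-[(E)-2-(4-methoxyphenyl)ethenyl]benzene | CC(C)[Si](Oc1cc(C[C@H](c2ccc(OC)cc2OC)c2c(OC)cc(OC)cc2/C=C/c2ccc(OC)cc2)cc(O[Si](C(C)C)(C(C)C)C(C)C)c1)(C(C)C)C(C)C | intermediate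
15 | 5-[(2R)-2-(2,4-dimethoxyphenyl)-2-{2,4-dimethoxy-6-[(E)-2-(4-methoxyphenyl)ethenyl]phenyl}ethyl]benzene-1,3-diol (key-step precursor) | Oc1cc(O)cc(C[C@H](c2ccc(OC)cc2OC)c2c(OC)cc(OC)cc2/C=C/c2ccc(OC)cc2)c1 | intermediate
16 | tetracyclic phenol with furan 1 (2R,3R) and the seven-membered ring (CH(aryl) R) (key-step product) | COc1ccc([C@@H]2Oc3cc(O)cc4c3[C@H]2c2cc(OC)cc(OC)c2[C@@H](c2ccc(OC)cc2OC)C4)cc1 | intermediate
17 | diethyl (3,5-dimethoxybenzyl)phosphonate | CCOP(=O)(Cc1cc(OC)cc(OC)c1)OCC | starting material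
18 | 2,4-dimethoxybenzaldehyde | COc1ccc(C=O)c(OC)c1 | starting material
19 | (E)-1-(2,4-dimethoxyphenyl)-2-(3,5-dimethoxyphenyl)ethene | COc1ccc(/C=C/c2cc(OC)cc(OC)c2)c(OC)c1 | intermediate
20 | nonamethyl ether of the target (furan 1 2R,3R; CH(aryl) R; furan 2 2S,3S) | COc1ccc([C@@H]2Oc3cc4c(c5c3[C@H]2c2cc(OC)cc(OC)c2[C@@H](c2ccc(OC)cc2OC)C5)[C@H](c2cc(OC)cc(OC)c2)[C@@H](c2ccc(OC)cc2OC)O4)cc1 | intermediate
21 | CNP0283541.1 | Oc1ccc([C@@H]2Oc3cc4c(c5c3[C@H]2c2cc(O)cc(O)c2[C@@H](c2ccc(O)cc2O)C5)[C@H](c2cc(O)cc(O)c2)[C@@H](c2ccc(O)cc2O)O4)cc1 | target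

**Count**

Total steps: 11. Longest linear sequence: 9 (steps 1, 2, 3, 5, 6, 7, 8, 10, 11).

**Steps most likely to fail**

1. Step 8 (key step). The stilbene radical cation may dimerise intermolecularly, the free resorcinol may be over-oxidised, or the C–C bond may form on the wrong alkene face. The fallback builds the same two rings by acid chemistry of known types and sets out from 12. Bromine–lithium exchange (n-BuLi, THF, −78 °C) gives the aryllithium F1, which is acylated with N-methoxy-N-methyl-2-(4-methoxyphenyl)acetamide to the ring B benzyl ketone F2. TBAF frees the resorcinol ketone F3. Catalytic TfOH in CH2Cl2 then brings about intramolecular Friedel–Crafts hydroxyalkylation and dehydration to the benzylidene-dibenzocycloheptene F4. In the same medium F4 is protonated at the ring carbon and the 4-methoxybenzyl cation is captured by the ortho phenol, with both centres formed under equilibrating conditions, which returns the route at 16.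

2. Step 10. The bond may form at the ring A carbon between the two oxygens, stilbene 19 may homodimerise, or attack on the wrong face may give the other trans diastereomer. The fallback uses catalyst control and sets out from 16. NBS (CH2Cl2, −78 °C) brominates ortho to the hydroxyl and para to the furan 1 oxygen to give the bromophenol F5, and 2,4-dimethoxybenzyl chloride with K2CO3 gives the benzyl ether F6. Bromine–lithium exchange gives the aryllithium F7, and N-methoxy-N-methyl-3,5-dimethoxybenzamide converts it into the diaryl ketone F8. Hydrazine gives the hydrazone F9, and MnO2 the diaryldiazomethane F10. A chiral dirhodium carboxylate such as Rh2(S-PTAD)4 (antipode chosen to set C-3 as S) then inserts the carbene into the benzylic ether C–H bond to give the cis-dihydrofuran F11. Acid (TFA, CH2Cl2) epimerises the O-benzylic C-2 to the trans isomer, which returns the route at 20.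

3. Step 2. Insertion of the di-ortho-substituted cinnamate may be slower than protodeboronation of the electron-rich boronic acid, or enantioselectivity may be low. The fallback replaces catalyst control by an auxiliary and sets out from 3. LiOH gives (E)-3-(2-bromo-4,6-dimethoxyphenyl)prop-2-enoic acid F12. Pivaloyl chloride and Et3N form the mixed pivalic anhydride F13, which acylates (S)-4-phenyloxazolidin-2-one in the presence of LiCl to the N-enoyl imide F14. (2,4-Dimethoxyphenyl)magnesium bromide with CuBr·SMe2 (THF, −40 to −10 °C) adds to the magnesium-chelated s-cis imide anti to the phenyl group, that is to the Si face of C-3, giving the (3R)-adduct F15. LiOH/H2O2 then releases the acid, which returns the route at 6.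

**Further compounds**

F1 | step 8 | aryllithium from 12 | CC(C)[Si](Oc1cc(C[C@H](c2ccc(OC)cc2OC)c2c(OC)cc(OC)cc2[Li])cc(O[Si](C(C)C)(C(C)C)C(C)C)c1)(C(C)C)C(C)C
F2 | step 8 | 1-{2-[(1R)-2-[3,5-bis(triisopropylsilyloxy)phenyl]-1-(2,4-dimethoxyphenyl)ethyl]-3,5-dimethoxyphenyl}-2-(4-methoxyphenyl)ethan-1-one | CC(C)[Si](Oc1cc(C[C@H](c2ccc(OC)cc2OC)c2c(OC)cc(OC)cc2C(=O)Cc2ccc(OC)cc2)cc(O[Si](C(C)C)(C(C)C)C(C)C)c1)(C(C)C)C(C)C
F3 | step 8 | 1-{2-[(1R)-2-(3,5-dihydroxyphenyl)-1-(2,4-dimethoxyphenyl)ethyl]-3,5-dimethoxyphenyl}-2-(4-methoxyphenyl)ethan-1-one | Oc1cc(O)cc(C[C@H](c2ccc(OC)cc2OC)c2c(OC)cc(OC)cc2C(=O)Cc2ccc(OC)cc2)c1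
F4 | step 8 | benzylidene-dibenzocycloheptene diol, (R) at CH(aryl), alkene geometry not controlled | Oc1cc(O)c2c(c1)C[C@H](c1ccc(OC)cc1OC)c1c(OC)cc(OC)cc1C2=Cc1ccc(OC)cc1
F5 | step 10 | bromophenol: 16 brominated on ring A between the hydroxyl and the CH2-bearing carbon | COc1ccc([C@@H]2Oc3cc(O)c(Br)c4c3[C@H]2c2cc(OC)cc(OC)c2[C@@H](c2ccc(OC)cc2OC)C4)cc1
F6 | step 10 | 2,4-dimethoxybenzyl ether of F5 | COc1ccc([C@@H]2Oc3cc(OCc5ccc(OC)cc5OC)c(Br)c4c3[C@H]2c2cc(OC)cc(OC)c2[C@@H](c2ccc(OC)cc2OC)C4)cc1
F7 | step 10 | aryllithium from F6 | COc1ccc([C@@H]2Oc3cc(OCc5ccc(OC)cc5OC)c([Li])c4c3[C@H]2c2cc(OC)cc(OC)c2[C@@H](c2ccc(OC)cc2OC)C4)cc1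
F8 | step 10 | ring A 3,5-dimethoxyphenyl ketone | COc1ccc([C@@H]2Oc3cc(OCc5ccc(OC)cc5OC)c(C(=O)c5cc(OC)cc(OC)c5)c4c3[C@H]2c2cc(OC)cc(OC)c2[C@@H](c2ccc(OC)cc2OC)C4)cc1
F9 | step 10 | hydrazone of F8 | COc1ccc([C@@H]2Oc3cc(OCc5ccc(OC)cc5OC)c(C(=NN)c5cc(OC)cc(OC)c5)c4c3[C@H]2c2cc(OC)cc(OC)c2[C@@H](c2ccc(OC)cc2OC)C4)cc1
F10 | step 10 | diaryldiazomethane from F9 | COc1ccc([C@@H]2Oc3cc(OCc5ccc(OC)cc5OC)c(C(=[N+]=[N-])c5cc(OC)cc(OC)c5)c4c3[C@H]2c2cc(OC)cc(OC)c2[C@@H](c2ccc(OC)cc2OC)C4)cc1
F11 | step 10 | cis-furan 2 isomer of 20 (furan 2 2R,3S) | COc1ccc([C@@H]2Oc3cc4c(c5c3[C@H]2c2cc(OC)cc(OC)c2[C@@H](c2ccc(OC)cc2OC)C5)[C@H](c2cc(OC)cc(OC)c2)[C@H](c2ccc(OC)cc2OC)O4)cc1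
F12 | step 2 | (E)-3-(2-bromo-4,6-dimethoxyphenyl)prop-2-enoic acid | OC(=O)/C=C/c1c(OC)cc(OC)cc1Br
F13 | step 2 | mixed anhydride of F12 with pivalic acid | CC(C)(C)C(=O)OC(=O)/C=C/c1c(OC)cc(OC)cc1Br
F14 | step 2 | (4S)-3-[(E)-3-(2-bromo-4,6-dimethoxyphenyl)prop-2-enoyl]-4-phenyloxazolidin-2-one | O=C(/C=C/c1c(OC)cc(OC)cc1Br)N1C(=O)OC[C@@H]1c1ccccc1
F15 | step 2 | (4S)-3-[(3R)-3-(2-bromo-4,6-dimethoxyphenyl)-3-(2,4-dimethoxyphenyl)propanoyl]-4-phenyloxazolidin-2-one | O=C(C[C@H](c1ccc(OC)cc1OC)c1c(OC)cc(OC)cc1Br)N1C(=O)OC[C@@H]1c1ccccc1
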